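**Retrosynthetic overview**

1. Numbering: the cyclobutane is C1 (bonded to ketone C11), C2 (quaternary, methyl), C8 (bonded to alkene carbon C9) and C7 (bonded to gem-dimethyl C6); C11–C10–C9 bridges C1/C8 (six-membered enone ring) and C3–C4–C5–C6 bridges C2/C7 (seven-membered ring).
2. The strategy rests on quaternary cyclobutane carbon C2, which carries a methyl group directly beside the C3 carbinol of the seven-membered ring; this is what remains when an exocyclic C2=CH2 alkene takes up a hydrogen atom at CH2 and an aldehyde carbon at C2.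
3. Disconnections, last to first: C5 methacrylate, C9=C10 (Saegusa–Ito), C3 isobutyrate, then C2–C3 (key step) back to keto aldehyde 19, a 6-methylidenebicyclo[3.1.1]heptan-2-one with the aldehyde arm on C7.
4. The six-membered ring comes from a C1–C11 allylsilane–aldehyde closure that also creates the C2 methylene; its precursor comes from a 3-substituted cyclobutanone by reagent-controlled desymmetrisation and Michael addition to methyl crotonate (C9–C11).
5. Ring order: cyclobutane by dichloroketene [2+2] on an (R)-reverse-prenyl carbinol (step 3), six-membered ring (step 9), seven-membered ring (step 12).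

Key step: step 12

Abbreviations: TBS = tert-butyldimethylsilyl, TMS = trimethylsilyl, Tf = trifluoromethanesulfonyl, R* = (3R)-3,5-bis(TBS-oxy)-2-methylpentan-2-yl (the C6–C3 side chain).

Assumption: the ligand and the lithium amide in the two reagent-controlled steps (1 and 5) are each defined as the enantiomer that gives the product as written.

Remark: C9 is formed as a mixture of epimers in step 5 and is written without configuration until it becomes sp2 in step 15.

**Step 1**
Reactants: 1 3-(TBS-oxy)propan-1-ol; 2 3-methylbuta-1,2-diene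
Product: 3 (3R)-1-(TBS-oxy)-4,4-dimethylhex-5-en-3-ol
Conditions: cyclometalated iridium C,O-benzoate catalyst from [Ir(cod)Cl]2, SEGPHOS of the handedness that gives (3R)-3, 4-cyano-3-nitrobenzoic acid, allyl acetate and Cs2CO3 (5 mol %), toluene, 50 °C, sealed tube
Reagents that add atoms: none
Why: Iridium-catalysed transfer-hydrogenative carbonyl tert-prenylation, in which the alcohol is dehydrogenated to the aldehyde, the allene is hydrometalated to a 1,1-dimethylallyl iridium species and its addition through a closed chair transition state on the chiral bisphosphine complex joins C5 to quaternary C6 and sets C5 as (R).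

**Step 2**
Reactants: 3 (3R)-1-(TBS-oxy)-4,4-dimethylhex-5-en-3-ol
Product: 4 (3R)-1,3-bis(TBS-oxy)-4,4-dimethylhex-5-ene
Conditions: TBSOTf, 2,6-lutidine, CH2Cl2, −78 → 0 °C
Reagents that add atoms: tert-butyldimethylsilyl trifluoromethanesulfonate, CC(C)(C)[Si](C)(C)OS(=O)(=O)C(F)(F)F
Why: Silylation of a hindered secondary alcohol with a silyl triflate and a non-nucleophilic base, which touches no stereocentre.

**Step 3**
Reactants: 4 (3R)-1,3-bis(TBS-oxy)-4,4-dimethylhex-5-ene; 5 trichloroacetyl chloride
Product: 7 2,2-dichloro-3-R*-cyclobutan-1-one (both C3 epimers), via dichloroketene 6 (not isolated)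
Conditions: Zn–Cu couple, POCl3, Et2O, reflux
Reagents that add atoms: none
Why: Thermal [2+2] cycloaddition of dichloroketene, made in situ by zinc dechlorination of 5, to the monosubstituted alkene, the carbonyl carbon bonding to the terminal CH2 so that the side chain sits at C3 of the cyclobutanone; the new ring carbon C7 forms as both epimers, which converge in step 4.

**Step 4**
Reactants: 7 2,2-dichloro-3-R*-cyclobutan-1-one
Product: 8 3-R*-cyclobutan-1-one
Conditions: Zn–Cu couple, NH4Cl, MeOH, rt
Reagents that add atoms: none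
Why: Reductive dechlorination of an α,α-dichloroketone by zinc under near-neutral conditions that spare both silyl ethers, giving a cyclobutanone whose two α-methylenes differ only through the remote C5 centre.

**Step 5**
Reactants: 8 3-R*-cyclobutan-1-one; 9 methyl (E)-but-2-enoate
Product: 11 methyl 3-[(1S,2R)-2-R*-4-oxocyclobutyl]butanoate (C9 epimers), via lithium enolate 10 (not isolated)
Conditions: C2-symmetric bis(1-phenylethyl)amine hydrochloride (1.05 equiv, enantiomer as required for enolate 10), n-BuLi (2.1 equiv), THF, −78 → 0 °C; 8 (slow addition), −100 °C; then 9, −78 → −40 °C; aq. NH4Cl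
Reagents that add atoms: none
Why: Enantiotopic-group-selective deprotonation of the 3-substituted cyclobutanone by the C2-symmetric chiral lithium amide, used as its LiCl complex so that the selectivity of an in situ quench is kept while the enolate stays free for a carbon electrophile, lets the reagent and not the remote C5 centre decide which methylene becomes the enolate carbon (future C8) and thereby fixes C7, and the kinetic Michael addition of lithium enolate 10 to the crotonate then occurs anti to the bulky C7 substituent so that the C8 arm ends trans to the side chain (also the thermodynamic arrangement), while C9 forms as an epimer mixture that is erased later.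

**Step 6**
Reactants: 11 methyl 3-[(1S,2R)-2-R*-4-oxocyclobutyl]butanoate
Product: 13 methyl 3-[(1S,4R)-4-R*-2-(trifluoromethylsulfonyloxy)cyclobut-2-en-1-yl]butanoate, via potassium enolate 12 (not isolated)
Conditions: KN(SiMe3)2, THF, −78 °C; PhNTf2, −78 → 0 °C
Reagents that add atoms: N-phenylbis(trifluoromethanesulfonimide), O=S(=O)(N(c1ccccc1)S(=O)(=O)C(F)(F)F)C(F)(F)F
Why: Kinetic deprotonation at the unsubstituted α-methylene (C1) rather than at the hindered C8 methine or the far less acidic ester, followed by O-sulfonylation of the enolate to the enol triflate.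

**Step 7**
Reactants: 13 the enol triflate; 14 (trimethylsilyl)methylmagnesium chloride
Product: 15 methyl 3-{(1S,4R)-4-R*-2-[(trimethylsilyl)methyl]cyclobut-2-en-1-yl}butanoate
Conditions: Pd(PPh3)4 (5 mol %), THF, 0 °C → rt
Reagents that add atoms: none
Why: Kumada cross-coupling of an enol triflate with the silylmethyl Grignard reagent under zerovalent palladium catalysis, the standard route to allylsilanes, the poorly nucleophilic Grignard reagent leaving the methyl ester alone at this temperature.

**Step 8**
Reactants: 15 the allylsilane ester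
Product: 16 3-{(1S,4R)-4-R*-2-[(trimethylsilyl)methyl]cyclobut-2-en-1-yl}butanal
Conditions: iBu2AlH (1.05 equiv), CH2Cl2, −78 °C; MeOH, then aq. Rochelle salt
Reagents that add atoms: none
Why: Partial reduction of the methyl ester through the tetrahedral aluminium hemiacetal that is stable at −78 °C, the allylsilane and silyl ethers being inert to the hydride.

**Step 9**
Reactants: 16 the allylsilane aldehyde
Product: 17 (1R,5S,7S)-7-R*-4-methyl-6-methylidenebicyclo[3.1.1]heptan-2-ol (C2 and C4 epimers; side chain anti to the three-carbon bridge)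
Conditions: BF3·OEt2 (1.2 equiv), CH2Cl2, −78 °C; aq. NaHCO3
Reagents that add atoms: none
Why: Intramolecular Hosomi–Sakurai allylation in which the activated aldehyde, held on one face by the C8 arm, is attacked by ring carbon C1 of the allylsilane with loss of silicon, forming C1–C11, closing the six-membered ring across the cyclobutane and shifting the double bond out to the C2 methylene; C1 can only be bonded on the face of the arm and both C11 carbinol epimers are used.

**Step 10**
Reactants: 17 the bicyclic alcohol
Product: 18 (1R,5S,7S)-7-[(3R)-3-(TBS-oxy)-5-hydroxy-2-methylpentan-2-yl]-4-methyl-6-methylidenebicyclo[3.1.1]heptan-2-ol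
Conditions: PPTS (cat.), MeOH, rt
Reagents that add atoms: none
Why: Acid-catalysed methanolysis cleaves the unhindered primary silyl ether much faster than the neopentyl-type secondary one at C5.

**Step 11**
Reactants: 18 the diol
Product: 19 (3R)-3-(TBS-oxy)-4-methyl-4-[(1R,5S,7S)-4-methyl-6-methylidene-2-oxobicyclo[3.1.1]heptan-7-yl]pentanal
Conditions: Dess–Martin periodinane (2.5 equiv), NaHCO3, CH2Cl2, 0 °C → rt
Reagents that add atoms: none
Why: Dess–Martin oxidation of the primary and the secondary alcohol in one operation, the β,γ-unsaturated ketone being unable to conjugate because C1 is a bridgehead and the buffered medium sparing the β-silyloxy aldehyde.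

**Step 12**
Reactants: 19 the keto aldehyde
Product: 22 tricyclic hydroxy ketone (C2 methyl; C3 hydroxyl; C5 TBS ether; C9 epimers), via alkylchromium dichloride 20 (not isolated), via chromium alkoxide 21 (not isolated)
Conditions: Co(salen) (10 mol %), N-fluoro-2,4,6-trimethylpyridinium tetrafluoroborate (1 equiv, slow addition), PhSiH3 (1.5 equiv), CrCl2 (3 equiv), THF–DMF, 0.005 M, 0 °C → rt; then H2O
Reagents that add atoms: none
Why: Proposed new method: a trivalent cobalt hydride, generated from Co(salen), the N-fluoropyridinium oxidant and PhSiH3, should transfer a hydrogen atom to the CH2 terminus of the C2 methylene, creating the C2 methyl group and a tertiary cyclobutyl radical; divalent chromium captures the radical as alkylchromium 20, which adds to the tethered aldehyde to give alkoxide 21 and, after hydrolysis, 22. The closest known reaction type is the intermolecular, branch-selective reductive coupling of 1,1-disubstituted alkenes with aldehydes by cobalt hydrogen-atom transfer and chromium; its intramolecular use at a cyclobutane carbon is the extension. The seven-membered ring (C2, C3, C4, C5, C6, C7 and C1 or C8) closes in a 7-exo-trig mode, nucleophilic C2 attacking carbonyl carbon C3 whose oxygen stays outside the ring. C2 is controlled by the tether, because the aldehyde chain hangs from C7 on the face anti to the C9–C11 bridge and can reach only that face of C2, leaving the new methyl syn to the bridge; C3 is controlled by a chair-like, chromium-bound transition state in which the C5 silyloxy group is pseudo-equatorial and the forming C3–O–Cr bond points to the C1 side, anti to it. The step needs hydrogen-atom transfer to the alkene and not to the carbonyl groups (secured by the methylenecyclobutane being the only unactivated, electron-rich alkene), radical capture faster than ring opening (secured by the poor overlap of the cyclobutyl radical orbital with its own ring bonds), and addition to the aldehyde and not the C11 ketone (secured by the tether and the aldehyde preference of organochromium reagents).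

**Step 13**
Reactants: 22 the tricyclic hydroxy ketone; 23 2-methylpropanoyl chloride
Product: 24 C3 isobutyrate of 22
Conditions: pyridine, DMAP (cat.), CH2Cl2, 0 °C → rt
Reagents that add atoms: none
Why: DMAP-catalysed acylation of the hindered secondary C3 alcohol, which retains the C3 configuration.

**Step 14**
Reactants: 24 the isobutyrate ketone
Product: 25 C11 trimethylsilyl enol ether (C10=C11) of 24
Conditions: TMSOTf, Et3N, CH2Cl2, 0 °C
Reagents that add atoms: trimethylsilyl trifluoromethanesulfonate, C[Si](C)(C)OS(=O)(=O)C(F)(F)F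
Why: Soft enolisation of the ketone with a silyl triflate and an amine, possible only toward C10 because C1 is a bridgehead of the bicyclo[3.1.1] unit, and too mild to enolise the ester.

**Step 15**
Reactants: 25 the silyl enol ether
Product: 26 C9=C10 enone (C5 TBS ether, C3 isobutyrate)
Conditions: Pd(OAc)2 (1.1 equiv), MeCN, rt
Reagents that add atoms: none
Why: Saegusa–Ito oxidation, in which palladation of the enol silane and β-hydride elimination install the C9–C10 double bond and remove the C9 stereocentre, so both epimers converge.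

**Step 16**
Reactants: 26 the silylated enone
Product: 27 C5 alcohol (C3 isobutyrate, enone)
Conditions: HF·pyridine, THF, 0 °C → rt
Reagents that add atoms: none
Why: Fluoride cleavage of the secondary silyl ether under mildly acidic conditions, which avoid 1,3-acyl migration and leave the enone and ester intact.

**Step 17**
Reactants: 27 the C5 alcohol; 28 2-methylprop-2-enoyl chloride
Product: 29 CNP0214356.1
Conditions: Et3N, DMAP (cat.), CH2Cl2, 0 °C → rt (trace BHT)
Reagents that add atoms: none
Why: DMAP-catalysed acylation of the C5 alcohol with the acid chloride gives the target without touching any stereocentre.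

**Compound list**

1 | 3-(TBS-oxy)propan-1-ol | CC(C)(C)[Si](C)(C)OCCCO | starting material
2 | 3-methylbuta-1,2-diene | CC(C)=C=C | starting material
3 | (3R)-1-(TBS-oxy)-4,4-dimethylhex-5-en-3-ol | C=CC(C)(C)[C@H](O)CCO[Si](C)(C)C(C)(C)C | intermediate
4 | (3R)-1,3-bis(TBS-oxy)-4,4-dimethylhex-5-ene | C=CC(C)(C)[C@H](O[Si](C)(C)C(C)(C)C)CCO[Si](C)(C)C(C)(C)C | intermediate
5 | trichloroacetyl chloride | ClC(Cl)(Cl)C(Cl)=O | starting material
6 | dichloroketene | ClC(Cl)=C=O | intermediate (not isolated)
7 | 2,2-dichloro-3-R*-cyclobutan-1-one (C3 epimers) | O=C1CC(C(C)(C)[C@H](O[Si](C)(C)C(C)(C)C)CCO[Si](C)(C)C(C)(C)C)C1(Cl)Cl | intermediate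
8 | 3-R*-cyclobutan-1-one | O=C1CC(C1)C(C)(C)[C@H](O[Si](C)(C)C(C)(C)C)CCO[Si](C)(C)C(C)(C)C | intermediate
9 | methyl (E)-but-2-enoate | C/C=C/C(=O)OC | starting material
10 | lithium (3R)-3-R*-cyclobut-1-en-1-olate | [Li+].[O-]C1=C[C@@H](C1)C(C)(C)[C@H](O[Si](C)(C)C(C)(C)C)CCO[Si](C)(C)C(C)(C)C | intermediate (not isolated)
11 | methyl 3-[(1S,2R)-2-R*-4-oxocyclobutyl]butanoate (C9 epimers) | COC(=O)CC(C)[C@H]1[C@@H](CC1=O)C(C)(C)[C@H](O[Si](C)(C)C(C)(C)C)CCO[Si](C)(C)C(C)(C)C | intermediate
12 | potassium enolate of 11 (C1=C2) | COC(=O)CC(C)[C@H]1[C@@H](C=C1[O-])C(C)(C)[C@H](O[Si](C)(C)C(C)(C)C)CCO[Si](C)(C)C(C)(C)C.[K+] | intermediate (not isolated)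
13 | methyl 3-[(1S,4R)-4-R*-2-(trifluoromethylsulfonyloxy)cyclobut-2-en-1-yl]butanoate | COC(=O)CC(C)[C@H]1[C@@H](C=C1OS(=O)(=O)C(F)(F)F)C(C)(C)[C@H](O[Si](C)(C)C(C)(C)C)CCO[Si](C)(C)C(C)(C)C | intermediate
14 | (trimethylsilyl)methylmagnesium chloride | C[Si](C)(C)C[Mg]Cl | starting material
15 | methyl 3-{(1S,4R)-4-R*-2-[(trimethylsilyl)methyl]cyclobut-2-en-1-yl}butanoate | COC(=O)CC(C)[C@H]1[C@@H](C=C1C[Si](C)(C)C)C(C)(C)[C@H](O[Si](C)(C)C(C)(C)C)CCO[Si](C)(C)C(C)(C)C | intermediate
16 | 3-{(1S,4R)-4-R*-2-[(trimethylsilyl)methyl]cyclobut-2-en-1-yl}butanal | O=CCC(C)[C@H]1[C@@H](C=C1C[Si](C)(C)C)C(C)(C)[C@H](O[Si](C)(C)C(C)(C)C)CCO[Si](C)(C)C(C)(C)C | intermediate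
17 | (1R,5S,7S)-7-R*-4-methyl-6-methylidenebicyclo[3.1.1]heptan-2-ol (C2, C4 epimers) | CC(C)(C)[Si](C)(C)OCC[C@@H](O[Si](C)(C)C(C)(C)C)C(C)(C)[C@H]1[C@H]2C(=C)[C@@H]1C(O)CC2C | intermediate
18 | (1R,5S,7S)-7-[(3R)-3-(TBS-oxy)-5-hydroxy-2-methylpentan-2-yl]-4-methyl-6-methylidenebicyclo[3.1.1]heptan-2-ol | OCC[C@@H](O[Si](C)(C)C(C)(C)C)C(C)(C)[C@H]1[C@H]2C(=C)[C@@H]1C(O)CC2C | intermediate
19 | (3R)-3-(TBS-oxy)-4-methyl-4-[(1R,5S,7S)-4-methyl-6-methylidene-2-oxobicyclo[3.1.1]heptan-7-yl]pentanal | O=CC[C@@H](O[Si](C)(C)C(C)(C)C)C(C)(C)[C@H]1[C@H]2C(=C)[C@@H]1C(=O)CC2C | intermediate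
20 | C2 alkylchromium dichloride of 19 (tertiary C2–Cr, C2 methyl) | O=CC[C@@H](O[Si](C)(C)C(C)(C)C)C(C)(C)[C@H]1[C@H]2C(C)([Cr](Cl)Cl)[C@@H]1C(=O)CC2C | intermediate (not isolated)
21 | chromium C3 alkoxide of 22 | CC(C)(C)[Si](C)(C)O[C@@H]1C[C@@H](O[Cr](Cl)Cl)[C@@]2(C)[C@@H]3C(=O)CC(C)[C@H]2[C@@H]3C1(C)C | intermediate (not isolated)
22 | tricyclic hydroxy ketone: C2 methyl, C3 hydroxyl, C5 TBS ether, C11 ketone, C9 epimers; C1, C2, C3, C5, C7, C8 arranged as in the target | CC(C)(C)[Si](C)(C)O[C@@H]1C[C@@H](O)[C@@]2(C)[C@@H]3C(=O)CC(C)[C@H]2[C@@H]3C1(C)C | intermediate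
23 | 2-methylpropanoyl chloride | CC(C)C(Cl)=O | starting material
24 | C3 isobutyrate of 22 | CC(C)(C)[Si](C)(C)O[C@@H]1C[C@@H](OC(=O)C(C)C)[C@@]2(C)[C@@H]3C(=O)CC(C)[C@H]2[C@@H]3C1(C)C | intermediate
25 | C11 trimethylsilyl enol ether of 24 | CC(C)(C)[Si](C)(C)O[C@@H]1C[C@@H](OC(=O)C(C)C)[C@@]2(C)[C@@H]3C(O[Si](C)(C)C)=CC(C)[C@H]2[C@@H]3C1(C)C | intermediate
26 | C9=C10 enone, C5 TBS ether, C3 isobutyrate | CC(C)(C)[Si](C)(C)O[C@@H]1C[C@@H](OC(=O)C(C)C)[C@@]2(C)[C@@H]3C(=O)C=C(C)[C@H]2[C@@H]3C1(C)C | intermediate
27 | C5 alcohol, C3 isobutyrate, enone | O[C@@H]1C[C@@H](OC(=O)C(C)C)[C@@]2(C)[C@@H]3C(=O)C=C(C)[C@H]2[C@@H]3C1(C)C | intermediate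
28 | 2-methylprop-2-enoyl chloride | C=C(C)C(Cl)=O | starting material
29 | CNP0214356.1: C5 methacrylate, C3 isobutyrate of the tricyclic enone, (1R,2R,3R,5R,7S,8R) in the overview numbering | C=C(C)C(=O)O[C@@H]1C[C@@H](OC(=O)C(C)C)[C@@]2(C)[C@@H]3C(=O)C=C(C)[C@H]2[C@@H]3C1(C)C | target

**Step count and risks**

Total steps: 17. Longest linear sequence: 17 steps (from alcohol 1).

1. Step 12 (proposed new method). The tertiary radical may take up a second hydrogen atom before chromium captures it, the N–F oxidant may be consumed by divalent chromium, or homolysis of the hindered C–Cr bond may outrun carbonyl addition. Fallback, from 19 back to 22: the iron-mediated hydrogen-atom-transfer reductive cyclisation that is established for alkene-tethered ketones (Fe(acac)3, PhSiH3, EtOH–ethylene glycol, 60 °C, high dilution). The same tertiary radical adds directly to the aldehyde carbon on the only face it can reach and the alkoxy radical is reduced, so no organochromium species is needed and no further compound is made (F0).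

2. Step 9. Protodesilylation of the allylsilane or intermolecular consumption of the aldehyde may outrun the strained bridging closure. Fallback, from ester 15 back to 19: the ring is closed at the acyl oxidation level instead. Saponification (LiOH, THF–H2O) gives the carboxylic acid F1; neutral chlorination with 1-chloro-N,N,2-trimethylprop-1-enylamine gives the acid chloride F2; SnCl4 (CH2Cl2, −78 °C) brings about intramolecular acylation of the allylsilane by the much more electrophilic acylium ion and gives the bis-silylated methylidene ketone F3 with C11 already a ketone; PPTS in MeOH frees the primary alcohol of hydroxy ketone F4, and Dess–Martin oxidation returns to 19.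

3. Step 5. Insufficient discrimination between the two α-methylenes, or equilibration of the enolate before the Michael addition, would give a mixture of C7 epimers that runs through the route as hard-to-separate diastereomers. Fallback, from 8 back to lithium enolate 10 (the intermediate of step 5): C7 is set by catalyst-controlled hydride delivery instead of deprotonation. Unselective enolisation with in situ silylation (LDA, TMSCl, THF, −78 °C) gives the trimethylsilyl enol ether F5 together with its C7 epimer F6; Saegusa–Ito oxidation of the mixture (Pd(OAc)2, MeCN) converges on cyclobutenone F7; copper hydride conjugate reduction with a chiral bisphosphine (Cu(OAc)2, DTBM-SEGPHOS of the appropriate hand, (EtO)2MeSiH, toluene) adds hydride to one face of C7 and leaves the regiodefined silyl enol ether F8; MeLi (THF, 0 °C) converts F8 into lithium enolate 10 in the absence of amine, and 10 is taken on with 9 as in step 5.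

**Further compounds**

F0 | step 12 | none | none
F1 | step 9 | 3-{(1S,4R)-4-R*-2-[(trimethylsilyl)methyl]cyclobut-2-en-1-yl}butanoic acid | OC(=O)CC(C)[C@H]1[C@@H](C=C1C[Si](C)(C)C)C(C)(C)[C@H](O[Si](C)(C)C(C)(C)C)CCO[Si](C)(C)C(C)(C)C
F2 | step 9 | 3-{(1S,4R)-4-R*-2-[(trimethylsilyl)methyl]cyclobut-2-en-1-yl}butanoyl chloride | ClC(=O)CC(C)[C@H]1[C@@H](C=C1C[Si](C)(C)C)C(C)(C)[C@H](O[Si](C)(C)C(C)(C)C)CCO[Si](C)(C)C(C)(C)C
F3 | step 9 | (1R,5S,7S)-7-R*-4-methyl-6-methylidenebicyclo[3.1.1]heptan-2-one | CC(C)(C)[Si](C)(C)OCC[C@@H](O[Si](C)(C)C(C)(C)C)C(C)(C)[C@H]1[C@H]2C(=C)[C@@H]1C(=O)CC2C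
F4 | step 9 | (1R,5S,7S)-7-[(3R)-3-(TBS-oxy)-5-hydroxy-2-methylpentan-2-yl]-4-methyl-6-methylidenebicyclo[3.1.1]heptan-2-one | OCC[C@@H](O[Si](C)(C)C(C)(C)C)C(C)(C)[C@H]1[C@H]2C(=C)[C@@H]1C(=O)CC2C
F5 | step 5 | trimethyl{[(3R)-3-R*-cyclobut-1-en-1-yl]oxy}silane | C[Si](C)(C)OC1=C[C@@H](C1)C(C)(C)[C@H](O[Si](C)(C)C(C)(C)C)CCO[Si](C)(C)C(C)(C)C
F6 | step 5 | trimethyl{[(3S)-3-R*-cyclobut-1-en-1-yl]oxy}silane (C7 epimer of F5) | C[Si](C)(C)OC1=C[C@H](C1)C(C)(C)[C@H](O[Si](C)(C)C(C)(C)C)CCO[Si](C)(C)C(C)(C)C
F7 | step 5 | 3-R*-cyclobut-2-en-1-one | O=C1C=C(C1)C(C)(C)[C@H](O[Si](C)(C)C(C)(C)C)CCO[Si](C)(C)C(C)(C)C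
F8 | step 5 | diethoxy(methyl){[(3R)-3-R*-cyclobut-1-en-1-yl]oxy}silane | CCO[Si](C)(OCC)OC1=C[C@@H](C1)C(C)(C)[C@H](O[Si](C)(C)C(C)(C)C)CCO[Si](C)(C)C(C)(C)C
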